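The vessel is closed and stirred at constant volume, so whatever leaves J stays in the flask, and we can keep books on it.

| flask | J | Q | remark | time |
|---|---|---|---|---|
| elm | 0.075 M | 1.5 equiv | run made earlier |  |
| noon | 0.050 M | 1.50 equiv |  | 80 min |
| midnight | 0.050 M | 2.00 equiv |  | 80 min |
| dusk | 0.050 M | 3.00 equiv |  | 80 min |

elm run (percent of the J charged)

| time / min | E / % | G / % |
|---|---|---|
| 2.00 | 15.5 | 25.8 |
| 5.00 | 31.6 | 18.1 |
| 10.0 | 39.3 | 7.1 |
| 15.0 | 41.6 | 2.9 |
| 20.0 | 43.5 | 1.9 |
| 30.0 | 47.8 | 1.3 |

(standard deviation of a reading: 1 percentage point)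

- a reading or a percentage of G counts all its forms, free or not

- E at the end, in percent of the J charged, for each flask in turn (noon, midnight, dusk)

The bench rule for a bis adduct is two Q per E, so the elm run, at 1.5 equiv, should reach 75.0%. It read 47.8% at 30.0 min, a fraction 0.637 of that, with G down to 1.3%, and here the rule stops working.

In the elm run E plus G read 49.7% at 5.00 min and 49.1% at 30.0 min, so about half of the charge went unseen. Were that J, the elm flask at 5.00 min would still hold Q worth 68.7% of the J charged beside it, yet the sum read no higher afterwards. We therefore assume that the unseen forms already carry one Q each.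

Dividing the rate of Q use by the rate of J use takes time out: each J lost costs one Q, and each E costs one more. In the noon flask the allowance, the equivalents of Q minus one, read as the most E that Q can pay for once J has gone, is 50.0%. On this reckoning Q is the limiting reagent in the noon flask.

| Flask | Q charged | Allowance |
|---|---|---|
| elm | 1.5 equiv | 50.0% |
| noon | 1.50 equiv | 50.0% |
| midnight | 2.00 equiv | 100% |
| dusk | 3.00 equiv | 200% |

If the steps are second order, the clock runs with concentration, and noon's concentration times time is 1.78 times that of elm's last reading. We therefore commit to E in the noon flask between about 47.8% and 50.0%. In the midnight and dusk flasks the allowance reaches the J charged, so the books give a ceiling of 100% there and we commit to no figure.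

The forecast says 57%, 70% and 85%, holding that “unreacted J, roughly half the charge” feeds E, and for the noon flask it stands above our allowance.

The flasks give E of 47.8% at noon, 67.3% at midnight and 78.9% at dusk.

    J + Q → G (k = 0.130 L mol⁻¹ s⁻¹)
    J + Q → L (k = 0.0740 L mol⁻¹ s⁻¹)
    Q + G → E (k = 0.100 L mol⁻¹ s⁻¹)
    Q + L → E (k = 0.0770 L mol⁻¹ s⁻¹)
    Q ⇌ D (K = 0.590, k = 0.0210 s⁻¹)
    X ⇌ G, rate k6*(cs6 - [G]) while solid is left; crystals form when [G] > cs6 (solubility = 17.0 mM, k = 0.0470 s⁻¹)
    G → Z (k = 0.00280 s⁻¹)

The noon flask's 47.8% lies 2.2 percentage points under its allowance of 50.0%, with Q down to 1.3% of its own charge and D at 5.95 × 10⁻⁴ M at 80.0 min. In the midnight flask J stands at 0% at 80.0 min, so the allowance of 100% can be traced. In percent of the J charged, it holds E at 67.3%, Q at 20.6% and D at 12.1%, together 100%.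

The runs are calculated from invented constants, noise included.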